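**Retrosynthetic overview**
1. Target 13 ⇐ flavanone 11: one hydrogenation saturates the C8 side chain and frees the 5-OH (benzyl ether).
2. 11 ⇐ chalcone 10: the O1–C2 bond, the only stereocentre and the pyranone ring (ring C) come from an enantioselective 6-endo oxa-Michael addition of the 2'-phenol to the enone.
3. 10 ⇐ ketone 7 + benzaldehyde 8: Claisen–Schmidt condensation brings in ring B.
4. 7 ⇐ aryl iodide 5 + alkene 6 (Heck); 5 ⇐ 3 (iodination ortho to the free phenol); 3 ⇐ 1 (mono-benzylation of the symmetric diol, which decides which phenol becomes O1).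
5. Ring order: ring A is bought, ring B arrives with benzaldehyde, ring C is the only ring made, in step 5.

Assumption: the given SMILES is the (2S)-flavanone; compounds 1, 2, 4, 6 and 8 are catalogue chemicals.

Catalyst A (step 5, made beforehand, not counted as a step): 1-[3,5-bis(trifluoromethyl)phenyl]-3-[3,3-dimethyl-1-{[tris(4-methoxyphenyl)-λ5-phosphanylidene]amino}butan-2-yl]thiourea, COc1ccc(cc1)P(=NCC(NC(=S)Nc1cc(cc(c1)C(F)(F)F)C(F)(F)F)C(C)(C)C)(c1ccc(OC)cc1)c1ccc(OC)cc1. It is a bifunctional iminophosphorane (BIMP) from enantiopure tert-leucine; its stereocentre is left unspecified in the SMILES.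

Handling note: 7, 10 and 11 carry an acid-labile aryl-conjugated allylic carbinol (it closes to a 2,2-dimethylchromene with acid). Chromatograph them on Et3N-deactivated silica and avoid strong acid.

**Route**

Step 1
Reactants: 1 1-(2,6-dihydroxy-4-methoxyphenyl)ethan-1-one; 2 benzyl bromide
Product: 3 1-[2-(benzyloxy)-6-hydroxy-4-methoxyphenyl]ethan-1-one
Conditions: BnBr (1.05 equiv), K2CO3 (1.1 equiv), acetone, reflux, 6 h
Reagents that add atoms: benzyl bromide (2), BrCc1ccccc1
Why: Williamson etherification of the symmetric diol stops at the mono-ether because the remaining phenol is held in a strong hydrogen bond to the acetyl carbonyl.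

Step 2
Reactants: 3 1-[2-(benzyloxy)-6-hydroxy-4-methoxyphenyl]ethan-1-one; 4 N-iodosuccinimide
Product: 5 1-[6-(benzyloxy)-2-hydroxy-3-iodo-4-methoxyphenyl]ethan-1-one
Conditions: NIS (1.05 equiv), TFA (10 mol %), MeCN, 0 °C to rt
Reagents that add atoms: N-iodosuccinimide (4), O=C1CCC(=O)N1I
Why: Electrophilic aromatic iodination goes ortho to the free chelated phenol at C3, which is less hindered than C5 (flanked by OMe and OBn), by analogy with the C3-selective halogenation of 2-hydroxy-4,6-dimethoxyacetophenone.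

Step 3
Reactants: 5 1-[6-(benzyloxy)-2-hydroxy-3-iodo-4-methoxyphenyl]ethan-1-one; 6 2-methylbut-3-en-2-ol
Product: 7 1-[6-(benzyloxy)-2-hydroxy-3-[(1E)-3-hydroxy-3-methylbut-1-en-1-yl]-4-methoxyphenyl]ethan-1-one
Conditions: 6 (3 equiv), Pd(OAc)2 (5 mol %), Bu4NCl (1 equiv), NaHCO3 (2.5 equiv), DMF, 80 °C
Reagents that add atoms: 2-methylbut-3-en-2-ol (6), C=CC(C)(C)O
Why: Mizoroki–Heck reaction under Jeffery conditions, in which zerovalent palladium inserts into the C–I bond, the aryl adds to the terminal alkene carbon, and β-hydride elimination can only occur toward the benzylic carbon (the carbinol carbon is quaternary), giving the (E)-alkene.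

Step 4
Reactants: 7 1-[6-(benzyloxy)-2-hydroxy-3-[(1E)-3-hydroxy-3-methylbut-1-en-1-yl]-4-methoxyphenyl]ethan-1-one; 8 benzaldehyde
Product: 10 (2E)-1-[6-(benzyloxy)-2-hydroxy-3-[(1E)-3-hydroxy-3-methylbut-1-en-1-yl]-4-methoxyphenyl]-3-phenylprop-2-en-1-one, via aldol adduct 9 (not isolated)
Conditions: PhCHO (1.5 equiv), KOH (50% aq.), EtOH, rt, 24 h; then aq. NH4Cl, 0 °C
Reagents that add atoms: benzaldehyde (8), O=Cc1ccccc1
Why: Claisen–Schmidt condensation, in which the ketone enolate adds to non-enolisable benzaldehyde and E1cB dehydration of aldol 9 gives the (E)-enone, while the 2'-phenoxide present in strong base holds the product in the open chalcone form.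

Step 5
Reactants: 10 (2E)-1-[6-(benzyloxy)-2-hydroxy-3-[(1E)-3-hydroxy-3-methylbut-1-en-1-yl]-4-methoxyphenyl]-3-phenylprop-2-en-1-one
Product: 11 (2S)-5-(benzyloxy)-8-[(1E)-3-hydroxy-3-methylbut-1-en-1-yl]-7-methoxy-2-phenyl-2,3-dihydro-4H-chromen-4-one
Conditions: catalyst A (10 mol %, enantiomer chosen so that (2S)-11 is formed), toluene, −20 °C, 24–48 h; filter cold through Et3N-deactivated silica
Reagents that add atoms: none
Why: Proposed new method: enantioselective 6-endo-trig oxa-Michael cyclisation of an unactivated 2'-hydroxychalcone under BIMP catalysis, in which the iminophosphorane (basic enough to break the OH···O=C chelate) deprotonates the 2'-phenol to a tight aminophosphonium phenoxide ion pair, the thiourea N–H pair binds the s-cis enone carbonyl, the tert-butyl group and P-aryl wall of the chosen enantiomer leave only the Si face of Cβ open to the phenoxide oxygen to give the (2S) centre, and the aminophosphonium N–H protonates the enolate to release the catalyst; the 6'-benzyloxy group twists the enone out of the arene plane and so favours ring closure, and low temperature in a non-polar solvent suppresses E1cB ring-opening; the closest known reaction types are BIMP-catalysed enantioselective intramolecular oxa-Michael additions of alcohols to α,β-unsaturated esters and amides and cinchona-thiourea cyclisations of ester-activated 2'-hydroxychalcones.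

Step 6
Reactants: 11 (2S)-5-(benzyloxy)-8-[(1E)-3-hydroxy-3-methylbut-1-en-1-yl]-7-methoxy-2-phenyl-2,3-dihydro-4H-chromen-4-one
Product: 13 (2S)-5-hydroxy-8-(3-hydroxy-3-methylbutyl)-7-methoxy-2-phenyl-2,3-dihydro-4H-chromen-4-one, via saturated benzyl ether 12 (not isolated)
Conditions: H2 (1 atm), 10% Pd/C, EtOAc, rt, 2–4 h
Reagents that add atoms: none
Why: Heterogeneous hydrogenation saturates the styrenyl C=C and then hydrogenolyses the aryl benzyl ether under neutral conditions that leave the aryl ketone, the tertiary alcohol and the C2 stereocentre untouched (no base, so no retro-oxa-Michael).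

**Compound list**
1 | 1-(2,6-dihydroxy-4-methoxyphenyl)ethan-1-one | CC(=O)c1c(O)cc(OC)cc1O | starting material
2 | benzyl bromide | BrCc1ccccc1 | starting material
3 | 1-[2-(benzyloxy)-6-hydroxy-4-methoxyphenyl]ethan-1-one | CC(=O)c1c(O)cc(OC)cc1OCc1ccccc1 | intermediate
4 | N-iodosuccinimide | O=C1CCC(=O)N1I | starting material
5 | 1-[6-(benzyloxy)-2-hydroxy-3-iodo-4-methoxyphenyl]ethan-1-one | CC(=O)c1c(O)c(I)c(OC)cc1OCc1ccccc1 | intermediate
6 | 2-methylbut-3-en-2-ol | C=CC(C)(C)O | starting material
7 | 1-[6-(benzyloxy)-2-hydroxy-3-[(1E)-3-hydroxy-3-methylbut-1-en-1-yl]-4-methoxyphenyl]ethan-1-one | CC(=O)c1c(O)c(/C=C/C(C)(C)O)c(OC)cc1OCc1ccccc1 | intermediate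
8 | benzaldehyde | O=Cc1ccccc1 | starting material
9 | 1-[6-(benzyloxy)-2-hydroxy-3-[(1E)-3-hydroxy-3-methylbut-1-en-1-yl]-4-methoxyphenyl]-3-hydroxy-3-phenylpropan-1-one (racemic aldol adduct) | OC(CC(=O)c1c(O)c(/C=C/C(C)(C)O)c(OC)cc1OCc1ccccc1)c1ccccc1 | intermediate
10 | (2E)-1-[6-(benzyloxy)-2-hydroxy-3-[(1E)-3-hydroxy-3-methylbut-1-en-1-yl]-4-methoxyphenyl]-3-phenylprop-2-en-1-one | O=C(/C=C/c1ccccc1)c1c(O)c(/C=C/C(C)(C)O)c(OC)cc1OCc1ccccc1 | intermediate
11 | (2S)-5-(benzyloxy)-8-[(1E)-3-hydroxy-3-methylbut-1-en-1-yl]-7-methoxy-2-phenyl-2,3-dihydro-4H-chromen-4-one | O=C1C[C@@H](c2ccccc2)Oc2c1c(OCc1ccccc1)cc(OC)c2/C=C/C(C)(C)O | intermediate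
12 | (2S)-5-(benzyloxy)-8-(3-hydroxy-3-methylbutyl)-7-methoxy-2-phenyl-2,3-dihydro-4H-chromen-4-one | O=C1C[C@@H](c2ccccc2)Oc2c1c(OCc1ccccc1)cc(OC)c2CCC(C)(C)O | intermediate
13 | (2S)-5-hydroxy-8-(3-hydroxy-3-methylbutyl)-7-methoxy-2-phenyl-2,3-dihydro-4H-chromen-4-one | COc1cc(O)c2c(c1CCC(C)(C)O)O[C@H](c1ccccc1)CC2=O | target

**Totals**
Total step count: 6. Longest linear sequence: 6 steps (1 → 3 → 5 → 7 → 10 → 11 → 13).

**Three steps most likely to fail**

Step 5 (the proposed oxa-Michael cyclisation). The risks are modest enantioselectivity, a racemic background cyclisation, and erosion of ee by base-induced ring opening of 11. The sense of induction must be confirmed on the first run by chiral HPLC and CD; the two catalyst enantiomers are equally accessible. The ee can be raised by recrystallising 11 or 13. Fallback with known chemistry, setting out from 10: heating 10 with NaOAc in EtOH at reflux gives racemic 5-(benzyloxy)-8-[(1E)-3-hydroxy-3-methylbut-1-en-1-yl]-7-methoxy-2-phenyl-2,3-dihydro-4H-chromen-4-one F4. Preparative HPLC on an amylose tris(3,5-dimethylphenylcarbamate) phase resolves it into 11 and (2R)-5-(benzyloxy)-8-[(1E)-3-hydroxy-3-methylbut-1-en-1-yl]-7-methoxy-2-phenyl-2,3-dihydro-4H-chromen-4-one F5. The unwanted enantiomer is returned to the racemate by the same NaOAc treatment (ring opening and reclosure) and resolved again. The route is rejoined at 11.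

Step 3 (Heck coupling). The iodide 5 is electron-rich and flanked by OH and OMe, so oxidative addition and alkene insertion may be slow and proto-deiodination may compete. Fallback, setting out from 5: a Suzuki–Miyaura coupling replaces carbopalladation by transmetalation. The partner is (3E)-2-methyl-4-(4,4,5,5-tetramethyl-1,3,2-dioxaborolan-2-yl)but-3-en-2-ol F3, a catalogue reagent that can otherwise be made from 2-methylbut-3-yn-2-ol and pinacolborane with catalytic Cp2Zr(H)Cl. Coupling with Pd(dppf)Cl2 and K2CO3 in dioxane/H2O at 80 °C rejoins the route at 7.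

Step 2 (iodination regiochemistry). Attack at C5 instead of C3 would give the isomer that leads to the 6-substituted flavanone; the outcome is checked by NOE (in 5 the single aromatic proton sees both OCH3 and OCH2Ph). Fallback, setting out from 1: the symmetric diol is iodinated first (NIS, 1.0 equiv, MeCN, 0 °C), where only one mono-iodide is possible, giving 1-(2,6-dihydroxy-3-iodo-4-methoxyphenyl)ethan-1-one F1. Heck coupling with 6 under the step 3 conditions gives 1-[2,6-dihydroxy-3-[(1E)-3-hydroxy-3-methylbut-1-en-1-yl]-4-methoxyphenyl]ethan-1-one F2. Benzylation (BnBr, K2CO3, acetone) then takes place at the less hindered 6-OH, away from the side chain, and the route is rejoined at 7.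

**Further compounds**
F1 | step 2 | 1-(2,6-dihydroxy-3-iodo-4-methoxyphenyl)ethan-1-one | CC(=O)c1c(O)c(I)c(OC)cc1O
F2 | step 2 | 1-[2,6-dihydroxy-3-[(1E)-3-hydroxy-3-methylbut-1-en-1-yl]-4-methoxyphenyl]ethan-1-one | CC(=O)c1c(O)c(/C=C/C(C)(C)O)c(OC)cc1O
F3 | step 3 | (3E)-2-methyl-4-(4,4,5,5-tetramethyl-1,3,2-dioxaborolan-2-yl)but-3-en-2-ol | CC(C)(O)/C=C/B1OC(C)(C)C(C)(C)O1
F4 | step 5 | racemic 5-(benzyloxy)-8-[(1E)-3-hydroxy-3-methylbut-1-en-1-yl]-7-methoxy-2-phenyl-2,3-dihydro-4H-chromen-4-one | O=C1CC(c2ccccc2)Oc2c1c(OCc1ccccc1)cc(OC)c2/C=C/C(C)(C)O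
F5 | step 5 | (2R)-5-(benzyloxy)-8-[(1E)-3-hydroxy-3-methylbut-1-en-1-yl]-7-methoxy-2-phenyl-2,3-dihydro-4H-chromen-4-one | O=C1C[C@H](c2ccccc2)Oc2c1c(OCc1ccccc1)cc(OC)c2/C=C/C(C)(C)O
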